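Cuts: (i) the lactone acyl–O bond (methyl ester + ring oxygen); (ii) the C7a–C3a bond of the carbocycle, which unfolds the six-membered ring to a 4-allenyl-4-methoxycyclobutenone; (iii) the bond from the four-ring carbinol carbon to the allene (cyclobutenedione + silyl alkynyl ketene acetal); (iv) the alkyne–CH bond (phenylacetylene + aryldiazoacetate) and the squarate–phenyl bond.
Enabling feature: the carbocycle C3a/C4/C5/C6/C7/C7a is the lactonised tautomer of an o-quinone methide (exocyclic C3=C3a next to the O-bearing C7a), with the C5 methoxy carbon para to C7a and the C6 oxygen between them.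
This is the pattern a squarate-derived 4-allenyl-4-alkoxycyclobutenone delivers on ring expansion: C7a = ketene carbon, C7/C6/C5 = the other three four-ring carbons, C4 and C3a = proximal and central allene carbons, C3 = allene terminus.
Forward order: four-membered ring from diisopropyl squarate, allenoate arm attached at its carbinol carbon, 4→6 ring expansion to the carbocycle with the exocyclic C=C already at the final oxidation level, then dealkylation and lactonisation to close the furanone.
Stereochemistry: the target has no stereocentre; its exocyclic C=C is fixed by the lactone ring, and the racemic centre and allene axis of the intermediates vanish in the ring expansion.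

Key step: step 7

Remark: the target is achiral, so "single enantiomer" needs no enantiocontrol; 8 and 10–12 are carried as racemates or diastereomer mixtures.

Step 1
Reactants: 1 diisopropyl squarate (3,4-diisopropoxycyclobut-3-ene-1,2-dione); 2 phenyllithium
Product: 4 3-isopropoxy-4-phenylcyclobut-3-ene-1,2-dione, via lithium alkoxide adduct 3 (not isolated)
Conditions: 2 (1.05 equiv), THF, −78 °C; TFAA, −78 °C to rt; aq. NH4Cl
Reagents that add atoms: none
Why: 1,2-addition of the aryllithium to a squarate carbonyl, then trifluoroacetylation and 1,2-carbonyl transposition with loss of one isopropyl group, is the standard squarate addition/rearrangement route to 3-alkoxy-4-arylcyclobutenediones.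

Step 2
Reactants: 5 methyl 2-[4-(benzyloxy)phenyl]acetate
Product: 6 methyl 2-[4-(benzyloxy)phenyl]-2-diazoacetate
Conditions: p-ABSA, DBU, MeCN, 0 °C to rt
Reagents that add atoms: 4-acetamidobenzenesulfonyl azide (p-ABSA), CC(=O)Nc1ccc(cc1)S(=O)(=O)N=[N+]=[N-]
Why: Regitz diazo transfer to the benzylic ester enolate is routine for methyl arylacetates, and the benzyl ether is inert.

Step 3
Reactants: 6 methyl 2-[4-(benzyloxy)phenyl]-2-diazoacetate; 7 phenylacetylene
Product: 8 methyl 2-[4-(benzyloxy)phenyl]-4-phenylbut-3-ynoate (racemic)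
Conditions: CuI (10 mol %), MeCN, rt, slow addition of 6
Reagents that add atoms: none
Why: copper(I)-catalysed alkyne–diazo cross-coupling (copper acetylide, carbene migratory insertion, protonation) should give the 3-alkynoate; any allenoate isomer can be taken along because step 4 converts both into the same enolate.

Step 4
Reactants: 8 methyl 2-[4-(benzyloxy)phenyl]-4-phenylbut-3-ynoate
Product: 9 {[2-[4-(benzyloxy)phenyl]-1-methoxy-4-phenylbut-1-en-3-yn-1-yl]oxy}trimethylsilane (silyl alkynyl ketene acetal, E/Z mixture, used crude)
Conditions: LiHMDS, THF, −78 °C; TMSCl, −78 to 0 °C; pentane, filtration under Ar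
Reagents that add atoms: chlorotrimethylsilane, C[Si](C)(C)Cl
Why: the doubly activated α-proton is removed irreversibly and the extended ester enolate is O-silylated (silyl ketene acetal formation).

Step 5
Reactants: 9 silyl alkynyl ketene acetal; 4 3-isopropoxy-4-phenylcyclobut-3-ene-1,2-dione
Product: 11 methyl 2-[4-(benzyloxy)phenyl]-4-(1-hydroxy-2-isopropoxy-4-oxo-3-phenylcyclobut-2-en-1-yl)-4-phenylbuta-2,3-dienoate (diastereomer mixture), via tertiary trimethylsilyl ether 10 (not isolated)
Conditions: HNTf2 (3 mol %), CH2Cl2, −78 °C; then 1 M aq. HCl, THF, 0 °C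
Reagents that add atoms: none
Why: Proposed new method: silylium activation (TMSNTf2 formed from HNTf2 and 9) of the ketone-type C2 carbonyl of 4 (flanked by C1=O and the alkoxy-bearing carbon, the one organolithiums attack in this ring system) should be followed by open-transition-state attack of 9 through its alkyne terminus, because the α-carbon is blocked by the aryl group and the silyl acetal; this creates the tetrasubstituted allenoate and transfers silicon to the tertiary alkoxide (10), shutting off retro-addition, and mild acid then frees the carbinol; the closest known reaction type is the γ-selective alkynylogous Mukaiyama aldol addition of silyl alkynyl ketene acetals to aldehydes, extended here to an activated cyclic 1,2-diketone.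

Step 6
Reactants: 11 tertiary cyclobutenol
Product: 12 methyl 2-[4-(benzyloxy)phenyl]-4-(2-isopropoxy-1-methoxy-4-oxo-3-phenylcyclobut-2-en-1-yl)-4-phenylbuta-2,3-dienoate
Conditions: MeI, Ag2O, 4 Å MS, MeCN, rt, dark
Reagents that add atoms: iodomethane, CI
Why: Purdie methylation etherifies the tertiary cyclobutenol without a free alkoxide (no retro-addition) and installs the future C5 methoxy group, which also blocks later collapse to a quinone.

Step 7
Reactants: 12 4-allenyl-4-methoxycyclobutenone
Product: 14 methyl 2-[4-(benzyloxy)phenyl]-2-(4-isopropoxy-3-methoxy-6-oxo-2,5-diphenylcyclohexa-2,4-dien-1-ylidene)acetate (o-quinone methide, E/Z mixture), via vinylketene 13 (not isolated)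
Conditions: PhMe (0.01 M, degassed), 110 °C
Reagents that add atoms: none
Why: Heating opens the cyclobutenone by conrotatory 4π electrocyclic cleavage of the C1–C4 bond to the vinylketene 13, the 4-methoxy donor rotating outward so that the allenyl group ends up cis to the ketene; the ketene C=C, the enol-ether C=C and the proximal allene C=C then undergo a thermal 6π electrocyclisation (bond from the ketene carbon to the central allene carbon) that closes the six-membered carbocycle and leaves the old allene terminus as the exocyclic C=C(Ar)CO2Me, giving the o-quinone methide 14 at the oxidation level of the target. The closest known reaction type is the thermal ring expansion of 4-allenylcyclobutenones to o-quinone methides, the allenyl member of the squarate-based 4-alkenylcyclobutenone to hydroquinone (Moore) rearrangement. The only ring closed is the carbocycle, by 6π electrocyclisation of a (Z)-dienylketene (a pericyclic closure, so polar ring-closure rules do not apply). No stereocentre is formed: the C4 centre and the allene axis of 12 are destroyed, and the geometry of the exocyclic bond is immaterial because the push–pull methide isomerises and is later locked by the lactone. The selectivities needed are inward rotation of the allene (secured by the outward-rotating 4-OMe), closure on the proximal allene π-bond (the only one that gives a six-membered ring), and no collapse to a quinone (secured by the O-methyl group on C4, which leaves the isopropoxy-bearing carbon as the only one able to become the carbonyl later).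

Step 8
Reactants: 14 o-quinone methide ester
Product: 16 3-(4-hydroxyphenyl)-5-methoxy-4,7-diphenyl-1-benzofuran-2,6-dione (target), via hydroxy quinone methide ester 15 (not isolated)
Conditions: BCl3, C6HMe5, CH2Cl2, −78 to 0 °C; MeOH/H2O quench; then TsOH·H2O (10 mol %), PhMe, 80 °C
Reagents that add atoms: none
Why: Lewis-acid ether cleavage (BCl3 with a cation scavenger) removes the benzyl and the carbonyl-conjugated isopropyl group but not the methyl ether; the freed vinylogous acid tautomerises to place OH on C7a, and acid-catalysed five-membered lactonisation with loss of methanol fixes the exocyclic alkene.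

Compound list
1 | diisopropyl squarate (3,4-diisopropoxycyclobut-3-ene-1,2-dione) | CC(C)OC1=C(OC(C)C)C(=O)C1=O | starting material
2 | phenyllithium | [Li]c1ccccc1 | starting material
3 | lithium 2,3-diisopropoxy-4-oxo-1-phenylcyclobut-2-en-1-olate (not isolated) | CC(C)OC1=C(OC(C)C)C(O[Li])(c2ccccc2)C1=O | intermediate
4 | 3-isopropoxy-4-phenylcyclobut-3-ene-1,2-dione | CC(C)OC1=C(c2ccccc2)C(=O)C1=O | intermediate
5 | methyl 2-[4-(benzyloxy)phenyl]acetate | COC(=O)Cc1ccc(OCc2ccccc2)cc1 | starting material
6 | methyl 2-[4-(benzyloxy)phenyl]-2-diazoacetate | COC(=O)C(=[N+]=[N-])c1ccc(OCc2ccccc2)cc1 | intermediate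
7 | phenylacetylene | C#Cc1ccccc1 | starting material
8 | methyl 2-[4-(benzyloxy)phenyl]-4-phenylbut-3-ynoate (racemic) | COC(=O)C(C#Cc1ccccc1)c1ccc(OCc2ccccc2)cc1 | intermediate
9 | {[2-[4-(benzyloxy)phenyl]-1-methoxy-4-phenylbut-1-en-3-yn-1-yl]oxy}trimethylsilane (E/Z mixture) | COC(O[Si](C)(C)C)=C(C#Cc1ccccc1)c1ccc(OCc2ccccc2)cc1 | intermediate
10 | methyl 2-[4-(benzyloxy)phenyl]-4-[2-isopropoxy-4-oxo-3-phenyl-1-(trimethylsilyloxy)cyclobut-2-en-1-yl]-4-phenylbuta-2,3-dienoate (not isolated, diastereomer mixture) | COC(=O)C(c1ccc(OCc2ccccc2)cc1)=C=C(c1ccccc1)C1(O[Si](C)(C)C)C(OC(C)C)=C(c2ccccc2)C1=O | intermediate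
11 | methyl 2-[4-(benzyloxy)phenyl]-4-(1-hydroxy-2-isopropoxy-4-oxo-3-phenylcyclobut-2-en-1-yl)-4-phenylbuta-2,3-dienoate (diastereomer mixture) | COC(=O)C(c1ccc(OCc2ccccc2)cc1)=C=C(c1ccccc1)C1(O)C(OC(C)C)=C(c2ccccc2)C1=O | intermediate
12 | methyl 2-[4-(benzyloxy)phenyl]-4-(2-isopropoxy-1-methoxy-4-oxo-3-phenylcyclobut-2-en-1-yl)-4-phenylbuta-2,3-dienoate (diastereomer mixture) | COC(=O)C(c1ccc(OCc2ccccc2)cc1)=C=C(c1ccccc1)C1(OC)C(OC(C)C)=C(c2ccccc2)C1=O | intermediate
13 | methyl 2-[4-(benzyloxy)phenyl]-6-isopropoxy-5-methoxy-8-oxo-4,7-diphenylocta-2,3,5,7-tetraenoate (vinylketene, not isolated) | COC(=O)C(c1ccc(OCc2ccccc2)cc1)=C=C(c1ccccc1)C(OC)=C(OC(C)C)C(c1ccccc1)=C=O | intermediate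
14 | methyl 2-[4-(benzyloxy)phenyl]-2-(4-isopropoxy-3-methoxy-6-oxo-2,5-diphenylcyclohexa-2,4-dien-1-ylidene)acetate (E/Z mixture) | COC(=O)C(c1ccc(OCc2ccccc2)cc1)=C1C(=O)C(c2ccccc2)=C(OC(C)C)C(OC)=C1c1ccccc1 | intermediate
15 | methyl 2-(4-hydroxyphenyl)-2-(6-hydroxy-3-methoxy-4-oxo-2,5-diphenylcyclohexa-2,5-dien-1-ylidene)acetate (not isolated) | COC(=O)C(c1ccc(O)cc1)=C1C(O)=C(c2ccccc2)C(=O)C(OC)=C1c1ccccc1 | intermediate
16 | 3-(4-hydroxyphenyl)-5-methoxy-4,7-diphenyl-1-benzofuran-2,6-dione | COC1=C(c2ccccc2)C2=C(c3ccc(O)cc3)C(=O)OC2=C(c2ccccc2)C1=O | target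

Total step count: 8. Longest linear sequence: 7 steps (steps 2–8, from 5); step 1 is the one-step side branch.

Steps most likely to fail

1. Step 5 (Proposed new method). What may go wrong: regiochemical leakage, either attack through the α-carbon of the ketene acetal (propargylic adduct), or silylium activation of the vinylogous-ester carbonyl leading to addition at C1 or to addition–elimination at the isopropoxy-bearing carbon. Fallback with known chemistry, setting out from 4 and returning at 16: 1-phenylvinyllithium F1, made from α-bromostyrene and t-BuLi (THF, −78 °C), is added to the C2 carbonyl of 4 and the alkoxide is methylated in the same flask with MeOTf (the standard organolithium/squarate protocol), giving 3-isopropoxy-4-methoxy-2-phenyl-4-(1-phenylethenyl)cyclobut-2-en-1-one F2. Thermolysis (PhMe, 110 °C) should give, by the classical 4-alkenylcyclobutenone ring expansion, 3-isopropoxy-4-methoxy-2,5-diphenylphenol F3, whose only free ring position is ortho to the hydroxyl group. Acid-mediated condensation with 4-hydroxymandelic acid (AcOH, cat. H2SO4, 90 °C; ortho-alkylation then lactonisation, the standard entry to 3-arylbenzofuranones) should give rac-3-(4-hydroxyphenyl)-6-isopropoxy-5-methoxy-4,7-diphenyl-1-benzofuran-2(3H)-one F4. BCl3 (CH2Cl2, −78 to 0 °C) removes the isopropyl group to give the leuco lactone rac-6-hydroxy-3-(4-hydroxyphenyl)-5-methoxy-4,7-diphenyl-1-benzofuran-2(3H)-one F5, and dehydrogenation with DDQ (1 equiv, dioxane, rt) gives 16.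

2. Step 7 (key step). What may go wrong: the o-quinone methide may oligomerise by hetero-Diels–Alder dimerisation at 110 °C, or the ketene may be diverted before the 6π closure. Fallback setting out from 12 and returning at 16: the allenoate of 12 is first reduced to the β,γ-unsaturated ester with Stryker's reagent ([(Ph3P)CuH]6, PhMe, rt; AcOH quench; hydride to the central allene carbon, kinetic α-protonation), giving methyl 2-[4-(benzyloxy)phenyl]-4-(2-isopropoxy-1-methoxy-4-oxo-3-phenylcyclobut-2-en-1-yl)-4-phenylbut-3-enoate F6. This is a normal 4-alkenylcyclobutenone, whose ring expansion is driven by aromatisation; thermolysis (p-xylene, 130 °C, then cat. TsOH) should give, after in situ lactonisation, rac-3-[4-(benzyloxy)phenyl]-6-isopropoxy-5-methoxy-4,7-diphenyl-1-benzofuran-2(3H)-one F7. BCl3/C6HMe5 (CH2Cl2, −78 to 0 °C) then gives the leuco lactone rac-6-hydroxy-3-(4-hydroxyphenyl)-5-methoxy-4,7-diphenyl-1-benzofuran-2(3H)-one F5, and DDQ gives 16.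

3. Step 8. What may go wrong: over-cleavage (loss of the C5 methyl ether through boron chelation with the newly freed C6 oxygen) or incomplete lactonisation. Fallback setting out from 14 and returning at 16: 14 is treated with 2 M aq. HCl in THF at 50 °C; Brønsted hydrolysis of the vinylogous isopropyl ester (addition–elimination of water at the isopropoxy carbon), tautomerisation and acid-catalysed lactonisation should give the O-benzyl ether of the target, 3-[4-(benzyloxy)phenyl]-5-methoxy-4,7-diphenyl-1-benzofuran-2,6-dione F8. The benzyl ether alone is then cleaved with BCl3/C6HMe5 at −78 °C (short contact), giving 16.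

Further compounds
F1 | step 5 | 1-phenylvinyllithium | [Li]C(=C)c1ccccc1
F2 | step 5 | 3-isopropoxy-4-methoxy-2-phenyl-4-(1-phenylethenyl)cyclobut-2-en-1-one (racemic) | C=C(c1ccccc1)C1(OC)C(OC(C)C)=C(c2ccccc2)C1=O
F3 | step 5 | 3-isopropoxy-4-methoxy-2,5-diphenylphenol | Oc1cc(-c2ccccc2)c(OC)c(OC(C)C)c1-c1ccccc1
F4 | step 5 | rac-3-(4-hydroxyphenyl)-6-isopropoxy-5-methoxy-4,7-diphenyl-1-benzofuran-2(3H)-one | COc1c(OC(C)C)c(-c2ccccc2)c2OC(=O)C(c3ccc(O)cc3)c2c1-c1ccccc1
F5 | step 5 | rac-6-hydroxy-3-(4-hydroxyphenyl)-5-methoxy-4,7-diphenyl-1-benzofuran-2(3H)-one | COc1c(O)c(-c2ccccc2)c2OC(=O)C(c3ccc(O)cc3)c2c1-c1ccccc1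
F6 | step 7 | methyl 2-[4-(benzyloxy)phenyl]-4-(2-isopropoxy-1-methoxy-4-oxo-3-phenylcyclobut-2-en-1-yl)-4-phenylbut-3-enoate (diastereomer mixture) | COC(=O)C(C=C(c1ccccc1)C1(OC)C(OC(C)C)=C(c2ccccc2)C1=O)c1ccc(OCc2ccccc2)cc1
F7 | step 7 | rac-3-[4-(benzyloxy)phenyl]-6-isopropoxy-5-methoxy-4,7-diphenyl-1-benzofuran-2(3H)-one | COc1c(OC(C)C)c(-c2ccccc2)c2OC(=O)C(c3ccc(OCc4ccccc4)cc3)c2c1-c1ccccc1
F8 | step 8 | 3-[4-(benzyloxy)phenyl]-5-methoxy-4,7-diphenyl-1-benzofuran-2,6-dione | COC1=C(c2ccccc2)C2=C(c3ccc(OCc4ccccc4)cc3)C(=O)OC2=C(c2ccccc2)C1=O
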